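**Retrosynthetic overview**

1. The cyclohexene ring is cut at two bonds at once: C1–C2 (acyl-bearing CH to prenyl-bearing CH) and C5–C6 (ring CH2 to phenyl-bearing CH). This Diels–Alder disconnection leads to benzofuranyl chalcone 8 and (E)-β-ocimene 9 and sets all three stereocentres in the last step.
2. Enabling feature: the ring double bond C3=C4 lies opposite the C1–C6 bond (cyclohexene retron) and C1 is α to the aryl ketone. That ketone sits on C7 of the benzofuran next to the free C6–OH, so phenol O and ketone O can be clamped by a chiral borate in a temporary six-membered chelate ring, which activates the enone, carries the chirality and is hydrolysed on work-up.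
3. Chalcone 8 comes from 7-acetylbenzofuran 5 and benzaldehyde (Claisen–Schmidt condensation).
4. The furan ring of 5 is annulated onto 2',6'-dihydroxy-4'-methoxyacetophenone 1 (O-alkylation with bromoacetaldehyde diethyl acetal, then acid cyclodehydration).
5. Order of ring formation: benzene ring bought, furan ring in step 2, cyclohexene ring in step 4.

Key step: step 4

Remark: (3E)-β-ocimene is taken as the purchasable, isomerically enriched terpene; any (3Z) isomer cannot reach the s-cis diene conformation without severe strain and should stay behind unreacted.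

**Route**

Step 1
Reactants: 1 2',6'-dihydroxy-4'-methoxyacetophenone; 2 bromoacetaldehyde diethyl acetal
Product: 3 1-[2-(2,2-diethoxyethoxy)-6-hydroxy-4-methoxyphenyl]ethanone
Conditions: 2 (1.2 equiv), K2CO3 (1.5 equiv), KI (0.1 equiv), DMF, 110 °C
Reagents that add atoms: none
Why: Williamson ether synthesis on one of the two equivalent phenols of 1; the remaining hydroxyl stays locked in a hydrogen bond to the ketone and is far less nucleophilic, so mono-alkylation should prevail.

Step 2
Reactants: 3 1-[2-(2,2-diethoxyethoxy)-6-hydroxy-4-methoxyphenyl]ethanone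
Product: 5 1-(6-hydroxy-4-methoxy-1-benzofuran-7-yl)ethanone, via dihydrobenzofuran ethyl ether 4 (not isolated)
Conditions: Amberlyst 15 (sulfonated polystyrene resin, polymer–C6H4SO3H), PhCl, 120 °C, EtOH distilled off
Reagents that add atoms: none
Why: Acid-catalysed cyclodehydration of an aryloxyacetaldehyde acetal (intramolecular Friedel–Crafts-type attack of the oxocarbenium ion, then loss of ethanol to aromatize the furan); the only free position ortho to the ether oxygen, which is also para to the free OH and ortho to OMe, takes the electrophile, so only the 7-acetyl benzofuran can form.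

Step 3
Reactants: 5 1-(6-hydroxy-4-methoxy-1-benzofuran-7-yl)ethanone; 6 benzaldehyde
Product: 8 (2E)-1-(6-hydroxy-4-methoxy-1-benzofuran-7-yl)-3-phenylprop-2-en-1-one, via aldol adduct 7 (not isolated)
Conditions: 6 (1.2 equiv), KOH (4 equiv), EtOH/H2O, 0 °C to rt; then aq. HCl to pH 3
Reagents that add atoms: none
Why: Claisen–Schmidt condensation of the methyl ketone with a non-enolizable aldehyde; E1cB dehydration of the aldol adduct should give the thermodynamically favoured (E)-enone.

Step 4
Reactants: 8 (2E)-1-(6-hydroxy-4-methoxy-1-benzofuran-7-yl)-3-phenylprop-2-en-1-one; 9 (E)-β-ocimene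
Product: 12 (6-hydroxy-4-methoxy-1-benzofuran-7-yl)[(1R,2S,6R)-3-methyl-2-(3-methylbut-2-en-1-yl)-6-phenylcyclohex-3-en-1-yl]methanone, via chalcone spiro-borate 10 (not isolated), via cycloadduct spiro-borate 11 (not isolated)
Conditions: B(OPh)3 (1.2 equiv), (S)-VANOL [(S)-3,3'-diphenyl-2,2'-bi-1-naphthol] (1.2 equiv), 4 Å MS, PhCF3, rt, 1 h; then 9 (5 equiv), rt to 40 °C; H2O/aq. NaHCO3 work-up, ligand recovered
Reagents that add atoms: none
Why: B(OPh)3, (S)-VANOL and the phenol of 8 should exchange to the tetracoordinate spiro-borate 10, in which boron bridges the benzofuran C6–O and the ketone O in a six-membered chelate, holds the enone s-cis and coplanar with the aryl ring and lowers its LUMO; 9 then adds in a concerted, asynchronous normal-demand Diels–Alder reaction, and hydrolysis of borate 11 on work-up releases 12 and the ligand. The closest known reaction type is the chiral biaryl-diol borate-promoted asymmetric Diels–Alder reaction of 2'-hydroxychalcones with acyclic 1,3-dienes. The cyclohexene ring is closed by an intermolecular [4+2] cycloaddition, suprafacial on both partners, in which the bond from the enone β-carbon to the diene CH2 terminus (C6–C5) leads and the bond between the acyl-bearing C1 and the prenyl-bearing C2 completes the ring. The trans relation of C1 and C6 is copied from the (E)-enone, the cis relation of C1 and C2 comes from the (E)-diene reacting through the endo transition state (diene over the chelated carbonyl), and the absolute configuration comes from the ligand: in the spiro-borate model the vaulted naphthalene of (S)-VANOL covers the enone face that would lead to (1S,6S), so addition to the open face should give (1R,2S,6R). Regioselectivity (unsubstituted CH2 terminus to the β-carbon, substituted terminus to the α-carbon) is secured by the polarized chelated enone meeting the less hindered, most nucleophilic diene terminus, and chemoselectivity by the fact that only the enone is activated by boron, while the trisubstituted side-chain alkene, any (3Z)-diene and the furan C2=C3 bond should not take part. The step needs endo and facial selectivity at the same time; a minor exo adduct (epimeric at C2 relative to C1 and C6) would be removed by chromatography.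

**Compound list**

1 | 2',6'-dihydroxy-4'-methoxyacetophenone [1-(2,6-dihydroxy-4-methoxyphenyl)ethanone] | COc1cc(O)c(C(C)=O)c(O)c1 | starting material
2 | bromoacetaldehyde diethyl acetal (2-bromo-1,1-diethoxyethane) | CCOC(CBr)OCC | starting material
3 | 1-[2-(2,2-diethoxyethoxy)-6-hydroxy-4-methoxyphenyl]ethanone | CCOC(COc1cc(OC)cc(O)c1C(C)=O)OCC | intermediate
4 | 1-(3-ethoxy-6-hydroxy-4-methoxy-2,3-dihydro-1-benzofuran-7-yl)ethanone, racemic, formed in the flask | CCOC1COc2c1c(OC)cc(O)c2C(C)=O | intermediate
5 | 1-(6-hydroxy-4-methoxy-1-benzofuran-7-yl)ethanone | COc1cc(O)c(C(C)=O)c2occc12 | intermediate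
6 | benzaldehyde | O=Cc1ccccc1 | starting material
7 | 3-hydroxy-1-(6-hydroxy-4-methoxy-1-benzofuran-7-yl)-3-phenylpropan-1-one, racemic, formed in the flask | COc1cc(O)c(C(=O)CC(O)c2ccccc2)c2occc12 | intermediate
8 | (2E)-1-(6-hydroxy-4-methoxy-1-benzofuran-7-yl)-3-phenylprop-2-en-1-one | COc1cc(O)c(C(=O)/C=C/c2ccccc2)c2occc12 | intermediate
9 | (E)-β-ocimene [(3E)-3,7-dimethylocta-1,3,6-triene] | C=C/C(C)=C/CC=C(C)C | starting material
10 | spiro-borate of 8: boron bound to the C6 phenolate O and the ketone O of 8 and to both naphtholate O of (S)-VANOL, formed in the flask (the (S) axis of the ligand is not encoded in the SMILES) | COc1cc2O[B-]3(Oc4c(-c5c(O3)c6ccccc6cc5-c5ccccc5)c(-c5ccccc5)cc5ccccc45)[O+]=C(/C=C/c3ccccc3)c2c2occc12 | intermediate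
11 | spiro-borate of cycloadduct 12 with the same boron–(S)-VANOL unit, formed in the flask (the (S) axis of the ligand is not encoded in the SMILES) | COc1cc2O[B-]3(Oc4c(-c5c(O3)c6ccccc6cc5-c5ccccc5)c(-c5ccccc5)cc5ccccc45)[O+]=C([C@@H]3[C@H](CC=C(C)C)C(C)=CC[C@H]3c3ccccc3)c2c2occc12 | intermediate
12 | (6-hydroxy-4-methoxy-1-benzofuran-7-yl)[(1R,2S,6R)-3-methyl-2-(3-methylbut-2-en-1-yl)-6-phenylcyclohex-3-en-1-yl]methanone | COc1cc(O)c(C(=O)[C@@H]2[C@H](CC=C(C)C)C(C)=CC[C@H]2c2ccccc2)c2occc12 | target

**Totals**

Total step count: 4. Longest linear sequence: 4 steps (1 → 3 → 5 → 8 → 12).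

**Steps most likely to fail**

Step 4. The facial selectivity or the endo/exo selectivity of the borate-promoted cycloaddition may be low, or the triene may oligomerize under the Lewis-acidic conditions. The sense of induction rests on the chelate model and is to be confirmed on the first adduct; if only the sense is wrong, the (R)-ligand is used. If the level of selectivity is poor, the fallback sets out from 8 and 9 and gives up catalyst control. The cycloaddition is run thermally (neat 9, sealed tube, 150 °C) to the racemic endo adduct (1RS,2SR,6RS)-(6-hydroxy-4-methoxy-1-benzofuran-7-yl)[3-methyl-2-(3-methylbut-2-en-1-yl)-6-phenylcyclohex-3-en-1-yl]methanone F1. Its phenol is acylated with (1S)-camphanic chloride (Et3N, DMAP, CH2Cl2) to two diastereomeric esters, the camphanate of the (1R,2S,6R) ketone F2 and the camphanate of the (1S,2R,6S) ketone F3, which are separated by chromatography or crystallization. Methanolysis of F2 (K2CO3, MeOH, 0 °C) comes back to the route at 12.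

Step 2. The oxocarbenium ion may attack a second electron-rich ring (oligomerization), or the acetal may hydrolyse without ring closure at the doubly flanked position. The fallback sets out from 1 and builds the furan by cross-coupling instead of electrophilic substitution. Mono-iodination (N-iodosuccinimide, DMF, 0 °C) should give 1-(2,6-dihydroxy-3-iodo-4-methoxyphenyl)ethanone F4. Sonogashira coupling with ethynyltrimethylsilane (Pd(PPh3)2Cl2, CuI, Et3N, DMF, 50 °C) should give 1-{2,6-dihydroxy-4-methoxy-3-[(trimethylsilyl)ethynyl]phenyl}ethanone F5. Treatment with Bu4NF in THF at reflux removes the silyl group and closes the furan by 5-endo-dig addition of the neighbouring phenol, coming back to the route at 5.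

Step 3. Conversion may stall because the chelated, doubly ortho-substituted ketone enolizes slowly as its phenoxide, or the 2'-hydroxychalcone may close to the flavanone by oxa-Michael addition. The fallback sets out from 5 and masks the phenol. Protection (NaH, MeOCH2Cl, DMF, 0 °C) should give 1-[4-methoxy-6-(methoxymethoxy)-1-benzofuran-7-yl]ethanone F6. Condensation with 6 (KOH, EtOH, rt) should give (2E)-1-[4-methoxy-6-(methoxymethoxy)-1-benzofuran-7-yl]-3-phenylprop-2-en-1-one F7. Cleavage of the acetal (HCl, MeOH, 40 °C) comes back to the route at 8.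

**Further compounds**

F1 | step 4 | racemic endo adduct, (1RS,2SR,6RS)-(6-hydroxy-4-methoxy-1-benzofuran-7-yl)[3-methyl-2-(3-methylbut-2-en-1-yl)-6-phenylcyclohex-3-en-1-yl]methanone (SMILES shows one enantiomer of the racemate) | COc1cc(O)c(C(=O)[C@@H]2[C@H](CC=C(C)C)C(C)=CC[C@H]2c2ccccc2)c2occc12
F2 | step 4 | (1S,4R)-camphanate ester of the C6 phenol of the (1R,2S,6R) ketone 12 | COc1cc(OC(=O)[C@@]23CC[C@@](C)(C(=O)O2)C3(C)C)c(C(=O)[C@@H]2[C@H](CC=C(C)C)C(C)=CC[C@H]2c2ccccc2)c2occc12
F3 | step 4 | (1S,4R)-camphanate ester of the C6 phenol of the (1S,2R,6S) ketone | COc1cc(OC(=O)[C@@]23CC[C@@](C)(C(=O)O2)C3(C)C)c(C(=O)[C@H]2[C@@H](CC=C(C)C)C(C)=CC[C@@H]2c2ccccc2)c2occc12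
F4 | step 2 | 1-(2,6-dihydroxy-3-iodo-4-methoxyphenyl)ethanone | COc1cc(O)c(C(C)=O)c(O)c1I
F5 | step 2 | 1-{2,6-dihydroxy-4-methoxy-3-[(trimethylsilyl)ethynyl]phenyl}ethanone | COc1cc(O)c(C(C)=O)c(O)c1C#C[Si](C)(C)C
F6 | step 3 | 1-[4-methoxy-6-(methoxymethoxy)-1-benzofuran-7-yl]ethanone | COCOc1cc(OC)c2ccoc2c1C(C)=O
F7 | step 3 | (2E)-1-[4-methoxy-6-(methoxymethoxy)-1-benzofuran-7-yl]-3-phenylprop-2-en-1-one | COCOc1cc(OC)c2ccoc2c1C(=O)/C=C/c1ccccc1
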